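**Retrosynthetic overview**
1. Target 28 ← acetylation of (S)-epoxy alcohol 27 ← Sharpless asymmetric epoxidation of 2-arylallyl alcohol 26. The oxirane is the only ring formed and is made second to last; the benzene ring is bought.
2. 26 ← stepwise unmasking and acylation of the triply differentiated 19 (phenol OPMB, benzylic OTBS, allylic OTBDPS): (R)-2-methylbutanoate first, then the angelate.
3. 19 ← 2-arylacrylate 17 ← key C–C bond: intermolecular aldol condensation of arylacetate 14 with formaldehyde 15.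
4. 14 ← Negishi coupling of aryl bromide 11 (from methyl 4-bromo-3-hydroxybenzoate 8) with the Reformatsky reagent of tert-butyl bromoacetate 12.
5. (R)-2-Methylbutanoic acid 7 ← Evans methylation of the butanoyl imide of (R)-4-benzyl-1,3-oxazolidin-2-one 1.

Assumption: the SMILES is read as the (Z)-2-methylbut-2-enoate (angelate) on the phenol, the (R)-2-methylbutanoate on the benzylic oxygen and R at the oxirane carbon; acid 7 is made because only its enantiomer is cheap.

**Route**

Step 1
Reactants: 1 (R)-4-benzyl-1,3-oxazolidin-2-one; 2 butanoyl chloride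
Product: 3 (R)-4-benzyl-3-butanoyl-1,3-oxazolidin-2-one
Conditions: Et3N, DMAP (cat.), CH2Cl2, 0 °C to rt
Reagents that add atoms: none
Why: DMAP-catalysed N-acylation of the oxazolidinone by the acid chloride is routine imide formation and leaves the auxiliary stereocentre untouched.

Step 2
Reactants: 3 (R)-4-benzyl-3-butanoyl-1,3-oxazolidin-2-one
Product: 5 (R)-4-benzyl-3-[(R)-2-methylbutanoyl]-1,3-oxazolidin-2-one, via sodium Z-enolate 4 (not isolated)
Conditions: NaN(SiMe3)2, THF, −78 °C; then MeI, −78 to −40 °C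
Reagents that add atoms: iodomethane, CI
Why: Evans asymmetric alkylation, in which the chelated sodium Z-enolate is methylated on the face opposite the benzyl group of the (R)-auxiliary and so sets the new α-stereocentre as R (the minor diastereomer is removed by chromatography or crystallisation).

Step 3
Reactants: 5 (R)-4-benzyl-3-[(R)-2-methylbutanoyl]-1,3-oxazolidin-2-one
Product: 7 (R)-2-methylbutanoic acid, via lithium peroxycarboxylate 6 (not isolated)
Conditions: LiOH, H2O2, THF/H2O (3:1), 0 °C; then Na2SO3 (aq); then HCl (aq) to pH 2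
Reagents that add atoms: hydrogen peroxide (as LiOOH), OO
Why: Hydroperoxide cleavage of the Evans imide, in which LiOOH attacks the exocyclic carbonyl selectively and sulfite reduction of the peracid salt followed by acidification frees the acid without epimerising the α-centre.

Step 4
Reactants: 8 methyl 4-bromo-3-hydroxybenzoate
Product: 9 methyl 4-bromo-3-[(4-methoxybenzyl)oxy]benzoate
Conditions: 4-MeOC6H4CH2Cl, K2CO3, DMF, 60 °C
Reagents that add atoms: 4-methoxybenzyl chloride, COc1ccc(CCl)cc1
Why: Williamson etherification of the acidic phenol gives a PMB ether that survives the hydride, organozinc and carbonate steps ahead and can be removed oxidatively later.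

Step 5
Reactants: 9 methyl 4-bromo-3-[(4-methoxybenzyl)oxy]benzoate
Product: 10 {4-bromo-3-[(4-methoxybenzyl)oxy]phenyl}methanol
Conditions: i-Bu2AlH, CH2Cl2, −78 to 0 °C
Reagents that add atoms: none
Why: Hydride reduction of the ester with i-Bu2AlH gives the benzylic alcohol without touching the aryl bromide or the benzyl ether.

Step 6
Reactants: 10 {4-bromo-3-[(4-methoxybenzyl)oxy]phenyl}methanol
Product: 11 {4-bromo-3-[(4-methoxybenzyl)oxy]benzyl}oxy(tert-butyl)dimethylsilane
Conditions: TBSCl, imidazole, DMF, rt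
Reagents that add atoms: tert-butyldimethylsilyl chloride, CC(C)(C)[Si](C)(C)Cl
Why: Standard imidazole-promoted silylation masks the primary C7 hydroxyl as a TBS ether that can later be cleaved in the presence of a TBDPS ether.

Step 7
Reactants: 11 {4-bromo-3-[(4-methoxybenzyl)oxy]benzyl}oxy(tert-butyl)dimethylsilane; 12 tert-butyl bromoacetate
Product: 14 tert-butyl 2-{4-[(tert-butyldimethylsilyloxy)methyl]-2-[(4-methoxybenzyl)oxy]phenyl}acetate, via Reformatsky reagent 13 (not isolated)
Conditions: 12, Zn dust (Me3SiCl-activated), THF, 40 °C; then 11, Pd2(dba)3 (2 mol %), XPhos (8 mol %), THF, 60 °C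
Reagents that add atoms: none
Why: Negishi cross-coupling of the zinc ester enolate with the aryl bromide under zerovalent palladium catalysis gives the arylacetate, and the neutral organozinc tolerates both ethers.

Step 8
Reactants: 14 tert-butyl 2-{4-[(tert-butyldimethylsilyloxy)methyl]-2-[(4-methoxybenzyl)oxy]phenyl}acetate; 15 formaldehyde (as paraformaldehyde)
Product: 17 tert-butyl 2-{4-[(tert-butyldimethylsilyloxy)methyl]-2-[(4-methoxybenzyl)oxy]phenyl}prop-2-enoate, via aldol adduct 16 (not isolated)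
Conditions: (CH2O)n, K2CO3, n-Bu4NI (cat.), toluene, 80 °C
Reagents that add atoms: none
Why: Key C–C bond formation by intermolecular crossed aldol reaction of the arylacetate enolate with non-enolisable formaldehyde, followed by E1cB dehydration of the β-hydroxy ester to the 2-arylacrylate (no stereocentre remains).

Step 9
Reactants: 17 tert-butyl 2-{4-[(tert-butyldimethylsilyloxy)methyl]-2-[(4-methoxybenzyl)oxy]phenyl}prop-2-enoate
Product: 18 2-{4-[(tert-butyldimethylsilyloxy)methyl]-2-[(4-methoxybenzyl)oxy]phenyl}prop-2-en-1-ol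
Conditions: i-Bu2AlH, CH2Cl2, −78 to 0 °C
Reagents that add atoms: none
Why: 1,2-Reduction of the acrylate ester with i-Bu2AlH in a non-coordinating solvent gives the 2-arylallyl alcohol without conjugate reduction.

Step 10
Reactants: 18 2-{4-[(tert-butyldimethylsilyloxy)methyl]-2-[(4-methoxybenzyl)oxy]phenyl}prop-2-en-1-ol
Product: 19 tert-butyl[(2-{4-[(tert-butyldimethylsilyloxy)methyl]-2-[(4-methoxybenzyl)oxy]phenyl}prop-2-en-1-yl)oxy]diphenylsilane
Conditions: TBDPSCl, imidazole, CH2Cl2, rt
Reagents that add atoms: tert-butyl(chloro)diphenylsilane, CC(C)(C)[Si](Cl)(c1ccccc1)c1ccccc1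
Why: Silylation of the allylic alcohol as the more acid-stable TBDPS ether makes the three oxygens mutually distinguishable.

Step 11
Reactants: 19 tert-butyl[(2-{4-[(tert-butyldimethylsilyloxy)methyl]-2-[(4-methoxybenzyl)oxy]phenyl}prop-2-en-1-yl)oxy]diphenylsilane
Product: 20 [4-{3-[(tert-butyldiphenylsilyl)oxy]prop-1-en-2-yl}-3-[(4-methoxybenzyl)oxy]phenyl]methanol
Conditions: camphor-10-sulfonic acid (10 mol %), MeOH/CH2Cl2 (1:1), 0 °C
Reagents that add atoms: none
Why: Selective acid-catalysed methanolysis removes the primary TBS ether much faster than the TBDPS ether, and the aryl PMB ether is stable to catalytic sulfonic acid at 0 °C.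

Step 12
Reactants: 20 [4-{3-[(tert-butyldiphenylsilyl)oxy]prop-1-en-2-yl}-3-[(4-methoxybenzyl)oxy]phenyl]methanol; 7 (R)-2-methylbutanoic acid
Product: 21 4-{3-[(tert-butyldiphenylsilyl)oxy]prop-1-en-2-yl}-3-[(4-methoxybenzyl)oxy]benzyl (R)-2-methylbutanoate
Conditions: DCC, DMAP (cat.), CH2Cl2, 0 °C to rt
Reagents that add atoms: none
Why: Steglich esterification of the unhindered benzylic alcohol at 0 °C acylates without epimerising the α-stereocentre of the acid.

Step 13
Reactants: 21 4-{3-[(tert-butyldiphenylsilyl)oxy]prop-1-en-2-yl}-3-[(4-methoxybenzyl)oxy]benzyl (R)-2-methylbutanoate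
Product: 22 4-{3-[(tert-butyldiphenylsilyl)oxy]prop-1-en-2-yl}-3-hydroxybenzyl (R)-2-methylbutanoate
Conditions: DDQ, CH2Cl2/aq. NaH2PO4–Na2HPO4 buffer pH 7 (10:1), 0 °C to rt
Reagents that add atoms: none
Why: Oxidative PMB cleavage by DDQ (hydride abstraction, then hydrolysis of the oxocarbenium ion) frees the phenol under neutral conditions that leave silyl ether, ester and alkene alone.

Step 14
Reactants: 22 4-{3-[(tert-butyldiphenylsilyl)oxy]prop-1-en-2-yl}-3-hydroxybenzyl (R)-2-methylbutanoate; 23 angelic acid [(Z)-2-methylbut-2-enoic acid]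
Product: 25 2-{3-[(tert-butyldiphenylsilyl)oxy]prop-1-en-2-yl}-5-{[(R)-2-methylbutanoyl]oxymethyl}phenyl (Z)-2-methylbut-2-enoate, via mixed anhydride 24 (not isolated)
Conditions: 23, 2,4,6-Cl3C6H2COCl, Et3N, toluene, rt; then 22, 60 °C
Reagents that add atoms: none
Why: Yamaguchi-type acylation in which the phenol attacks the unhindered angeloyl carbonyl of the mixed anhydride, and the absence of a nucleophilic catalyst that could add reversibly to the enoate keeps the Z geometry.

Step 15
Reactants: 25 2-{3-[(tert-butyldiphenylsilyl)oxy]prop-1-en-2-yl}-5-{[(R)-2-methylbutanoyl]oxymethyl}phenyl (Z)-2-methylbut-2-enoate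
Product: 26 2-(3-hydroxyprop-1-en-2-yl)-5-{[(R)-2-methylbutanoyl]oxymethyl}phenyl (Z)-2-methylbut-2-enoate
Conditions: HF·pyridine, pyridine/THF, 0 °C to rt
Reagents that add atoms: none
Why: Fluoride desilylation under buffered, slightly acidic conditions frees the allylic alcohol without generating an alkoxide that could take over the neighbouring aryl ester (26 is used at once).

Step 16
Reactants: 26 2-(3-hydroxyprop-1-en-2-yl)-5-{[(R)-2-methylbutanoyl]oxymethyl}phenyl (Z)-2-methylbut-2-enoate
Product: 27 2-[(S)-2-(hydroxymethyl)oxiran-2-yl]-5-{[(R)-2-methylbutanoyl]oxymethyl}phenyl (Z)-2-methylbut-2-enoate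
Conditions: Ti(OiPr)4 (10 mol %), L-(+)-diisopropyl tartrate (14 mol %), t-BuOOH, 4 Å MS, CH2Cl2, −20 °C
Reagents that add atoms: tert-butyl hydroperoxide, CC(C)(C)OO
Why: Sharpless asymmetric epoxidation, in which the titanium-bound allylic alcohol receives oxygen on the face dictated by L-(+)-tartrate to give the (S)-2-arylglycidol, while the electron-poor angelate double bond has no directing hydroxyl and is not epoxidised.

Step 17
Reactants: 27 2-[(S)-2-(hydroxymethyl)oxiran-2-yl]-5-{[(R)-2-methylbutanoyl]oxymethyl}phenyl (Z)-2-methylbut-2-enoate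
Product: 28 2-[(R)-2-(acetoxymethyl)oxiran-2-yl]-5-{[(R)-2-methylbutanoyl]oxymethyl}phenyl (Z)-2-methylbut-2-enoate
Conditions: Ac2O, pyridine, CH2Cl2, 0 °C
Reagents that add atoms: acetic anhydride, CC(=O)OC(C)=O
Why: Mild acetylation of the primary alcohol leaves the oxirane stereocentre untouched, and the descriptor changes from S to R only because the CIP ranking of the two CH2O arms is swapped.

**Compound list**
1 | (R)-4-benzyl-1,3-oxazolidin-2-one | O=C1N[C@H](Cc2ccccc2)CO1 | starting material
2 | butanoyl chloride | CCCC(=O)Cl | starting material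
3 | (R)-4-benzyl-3-butanoyl-1,3-oxazolidin-2-one | CCCC(=O)N1[C@H](Cc2ccccc2)COC1=O | intermediate
4 | sodium (Z)-enolate of 3 (formed in the flask) | CC/C=C(\[O-])N1[C@H](Cc2ccccc2)COC1=O.[Na+] | intermediate
5 | (R)-4-benzyl-3-[(R)-2-methylbutanoyl]-1,3-oxazolidin-2-one | CC[C@@H](C)C(=O)N1[C@H](Cc2ccccc2)COC1=O | intermediate
6 | lithium (R)-2-methylbutaneperoxoate (formed in the flask) | CC[C@@H](C)C(=O)O[O-].[Li+] | intermediate
7 | (R)-2-methylbutanoic acid | CC[C@@H](C)C(=O)O | intermediate
8 | methyl 4-bromo-3-hydroxybenzoate | COC(=O)c1ccc(Br)c(O)c1 | starting material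
9 | methyl 4-bromo-3-[(4-methoxybenzyl)oxy]benzoate | COC(=O)c1ccc(Br)c(OCc2ccc(OC)cc2)c1 | intermediate
10 | {4-bromo-3-[(4-methoxybenzyl)oxy]phenyl}methanol | OCc1ccc(Br)c(OCc2ccc(OC)cc2)c1 | intermediate
11 | {4-bromo-3-[(4-methoxybenzyl)oxy]benzyl}oxy(tert-butyl)dimethylsilane | CC(C)(C)[Si](C)(C)OCc1ccc(Br)c(OCc2ccc(OC)cc2)c1 | intermediate
12 | tert-butyl bromoacetate | CC(C)(C)OC(=O)CBr | starting material
13 | (2-tert-butoxy-2-oxoethyl)zinc bromide, Reformatsky reagent (formed in the flask) | CC(C)(C)OC(=O)C[Zn]Br | intermediate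
14 | tert-butyl 2-{4-[(tert-butyldimethylsilyloxy)methyl]-2-[(4-methoxybenzyl)oxy]phenyl}acetate | CC(C)(C)OC(=O)Cc1ccc(CO[Si](C)(C)C(C)(C)C)cc1OCc1ccc(OC)cc1 | intermediate
15 | formaldehyde (used as paraformaldehyde) | C=O | starting material
16 | racemic tert-butyl 2-{4-[(tert-butyldimethylsilyloxy)methyl]-2-[(4-methoxybenzyl)oxy]phenyl}-3-hydroxypropanoate, aldol adduct (formed in the flask) | CC(C)(C)OC(=O)C(CO)c1ccc(CO[Si](C)(C)C(C)(C)C)cc1OCc1ccc(OC)cc1 | intermediate
17 | tert-butyl 2-{4-[(tert-butyldimethylsilyloxy)methyl]-2-[(4-methoxybenzyl)oxy]phenyl}prop-2-enoate | CC(C)(C)OC(=O)C(=C)c1ccc(CO[Si](C)(C)C(C)(C)C)cc1OCc1ccc(OC)cc1 | intermediate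
18 | 2-{4-[(tert-butyldimethylsilyloxy)methyl]-2-[(4-methoxybenzyl)oxy]phenyl}prop-2-en-1-ol | C=C(CO)c1ccc(CO[Si](C)(C)C(C)(C)C)cc1OCc1ccc(OC)cc1 | intermediate
19 | tert-butyl[(2-{4-[(tert-butyldimethylsilyloxy)methyl]-2-[(4-methoxybenzyl)oxy]phenyl}prop-2-en-1-yl)oxy]diphenylsilane | C=C(CO[Si](c1ccccc1)(c1ccccc1)C(C)(C)C)c1ccc(CO[Si](C)(C)C(C)(C)C)cc1OCc1ccc(OC)cc1 | intermediate
20 | [4-{3-[(tert-butyldiphenylsilyl)oxy]prop-1-en-2-yl}-3-[(4-methoxybenzyl)oxy]phenyl]methanol | C=C(CO[Si](c1ccccc1)(c1ccccc1)C(C)(C)C)c1ccc(CO)cc1OCc1ccc(OC)cc1 | intermediate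
21 | 4-{3-[(tert-butyldiphenylsilyl)oxy]prop-1-en-2-yl}-3-[(4-methoxybenzyl)oxy]benzyl (R)-2-methylbutanoate | C=C(CO[Si](c1ccccc1)(c1ccccc1)C(C)(C)C)c1ccc(COC(=O)[C@H](C)CC)cc1OCc1ccc(OC)cc1 | intermediate
22 | 4-{3-[(tert-butyldiphenylsilyl)oxy]prop-1-en-2-yl}-3-hydroxybenzyl (R)-2-methylbutanoate | C=C(CO[Si](c1ccccc1)(c1ccccc1)C(C)(C)C)c1ccc(COC(=O)[C@H](C)CC)cc1O | intermediate
23 | angelic acid, (Z)-2-methylbut-2-enoic acid | C/C=C(/C)C(=O)O | starting material
24 | (Z)-2-methylbut-2-enoic 2,4,6-trichlorobenzoic anhydride (formed in the flask) | C/C=C(/C)C(=O)OC(=O)c1c(Cl)cc(Cl)cc1Cl | intermediate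
25 | 2-{3-[(tert-butyldiphenylsilyl)oxy]prop-1-en-2-yl}-5-{[(R)-2-methylbutanoyl]oxymethyl}phenyl (Z)-2-methylbut-2-enoate | C/C=C(/C)C(=O)Oc1cc(COC(=O)[C@H](C)CC)ccc1C(=C)CO[Si](c1ccccc1)(c1ccccc1)C(C)(C)C | intermediate
26 | 2-(3-hydroxyprop-1-en-2-yl)-5-{[(R)-2-methylbutanoyl]oxymethyl}phenyl (Z)-2-methylbut-2-enoate | C/C=C(/C)C(=O)Oc1cc(COC(=O)[C@H](C)CC)ccc1C(=C)CO | intermediate
27 | 2-[(S)-2-(hydroxymethyl)oxiran-2-yl]-5-{[(R)-2-methylbutanoyl]oxymethyl}phenyl (Z)-2-methylbut-2-enoate | C/C=C(/C)C(=O)Oc1cc(COC(=O)[C@H](C)CC)ccc1[C@]1(CO)CO1 | intermediate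
28 | 2-[(R)-2-(acetoxymethyl)oxiran-2-yl]-5-{[(R)-2-methylbutanoyl]oxymethyl}phenyl (Z)-2-methylbut-2-enoate (CNP0256757.1) | C/C=C(/C)C(=O)Oc1cc(COC(=O)[C@H](C)CC)ccc1[C@]1(COC(C)=O)CO1 | target

**Step count**
Total: 17 steps. Longest linear sequence: 14 steps (8 → 28, steps 4–17); the acid 7 comes from a 3-step side branch (steps 1–3) and joins at step 12.

**Three steps most likely to fail, with fallbacks**

Step 8 (aldol condensation of 14 with 15). The risks are Michael addition of the enolate to the acrylate product, double hydroxymethylation and polymerisation of 17. The fallback sets out from 14 and comes back at 17. Compound 14 is deprotonated with LiN(SiMe3)2 in THF at −78 °C and the enolate is trapped with dimethylmethyleneammonium iodide (CH2=NMe2+ I−) in an intermolecular Mannich reaction. This gives racemic tert-butyl 3-(dimethylamino)-2-{4-[(tert-butyldimethylsilyloxy)methyl]-2-[(4-methoxybenzyl)oxy]phenyl}propanoate F1. Quaternisation with MeI gives the trimethylammonium iodide of F1, namely 3-tert-butoxy-2-{4-[(tert-butyldimethylsilyloxy)methyl]-2-[(4-methoxybenzyl)oxy]phenyl}-N,N,N-trimethyl-3-oxopropan-1-aminium iodide F2. Elimination of trimethylamine with NaHCO3 in CH2Cl2/H2O at rt then gives 17. The methylene unit is delivered stoichiometrically at low temperature, so over-addition and base-mediated dimerisation are avoided.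

Step 14 (angeloylation of 22). The risks are Z-to-E isomerisation to the tiglate and sluggish acyl transfer. The fallback sets out from 22 and comes back at 25, and it builds the Z double bond on the ester instead of transferring it. Phenol 22 is esterified with 2-[bis(2,2,2-trifluoroethoxy)phosphoryl]propanoic acid (DCC, cat. DMAP, CH2Cl2). This gives 2-{3-[(tert-butyldiphenylsilyl)oxy]prop-1-en-2-yl}-5-{[(R)-2-methylbutanoyl]oxymethyl}phenyl 2-[bis(2,2,2-trifluoroethoxy)phosphoryl]propanoate F3 as a mixture of epimers at the phosphonate carbon, which is inconsequential. Still–Gennari olefination with acetaldehyde (KN(SiMe3)2, 18-crown-6, THF, −78 °C) then gives the Z-trisubstituted enoate 25 under kinetic control.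

Step 16 (Sharpless epoxidation of 26). The risks are acyl transfer from the aryl ester to the titanium-bound alkoxide, opening of the benzylic tertiary epoxide, and a lower ee than usual for a 2-aryl allylic alcohol. The fallback sets out from 26 and comes back at 28. Compound 26 is acetylated first (Ac2O, pyridine, 0 °C) to 2-(3-acetoxyprop-1-en-2-yl)-5-{[(R)-2-methylbutanoyl]oxymethyl}phenyl (Z)-2-methylbut-2-enoate F4, which has no free hydroxyl. The 1,1-disubstituted styrene-type double bond is then epoxidised without a directing group by a Shi-type chiral dioxirane. The catalyst is the glucose-derived N-aryl oxazolidinone ketone developed for 1,1-disubstituted olefins, used with KHSO5 (as 2KHSO5·KHSO4·K2SO4) in a K2CO3/AcOH buffer at about pH 8 in dimethoxyethane/H2O at 0 °C. This gives 28 directly. The enantiomer of the ketone is chosen by comparing the product with the data of the natural product. The unwanted epimer at the oxirane carbon is a diastereomer of 28 and is removed by preparative HPLC. The angelate double bond is electron-poor and reacts much more slowly with the dioxirane.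

**Further compounds**
F1 | step 8 | racemic tert-butyl 3-(dimethylamino)-2-{4-[(tert-butyldimethylsilyloxy)methyl]-2-[(4-methoxybenzyl)oxy]phenyl}propanoate | CC(C)(C)OC(=O)C(CN(C)C)c1ccc(CO[Si](C)(C)C(C)(C)C)cc1OCc1ccc(OC)cc1
F2 | step 8 | racemic 3-tert-butoxy-2-{4-[(tert-butyldimethylsilyloxy)methyl]-2-[(4-methoxybenzyl)oxy]phenyl}-N,N,N-trimethyl-3-oxopropan-1-aminium iodide | CC(C)(C)OC(=O)C(C[N+](C)(C)C)c1ccc(CO[Si](C)(C)C(C)(C)C)cc1OCc1ccc(OC)cc1.[I-]
F3 | step 14 | 2-{3-[(tert-butyldiphenylsilyl)oxy]prop-1-en-2-yl}-5-{[(R)-2-methylbutanoyl]oxymethyl}phenyl 2-[bis(2,2,2-trifluoroethoxy)phosphoryl]propanoate | CC(C(=O)Oc1cc(COC(=O)[C@H](C)CC)ccc1C(=C)CO[Si](c1ccccc1)(c1ccccc1)C(C)(C)C)P(=O)(OCC(F)(F)F)OCC(F)(F)F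
F4 | step 16 | 2-(3-acetoxyprop-1-en-2-yl)-5-{[(R)-2-methylbutanoyl]oxymethyl}phenyl (Z)-2-methylbut-2-enoate | C/C=C(/C)C(=O)Oc1cc(COC(=O)[C@H](C)CC)ccc1C(=C)COC(C)=O
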